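We read the flask at 6.0 h, well past the fast part of the earlier runs: in the delta run the solid substrate drops to 41.3% by 1.33 h and creeps after that.

the same everywhere: solid substrate 21 mM; second nucleophile 10.5 mM
- gamma: first nucleophile 42 mM; run made earlier
- delta: first nucleophile 170 mM; run made earlier
- flask: first nucleophile 84.0 mM; time 6.0 h

| run | time / h | target / % | solid substrate / % |
|---|---|---|---|
| gamma | 0.667 | 0.4 | 48.5 |
| gamma | 1.33 | 0.2 | 42.6 |
| gamma | 2.00 | 1.6 | 40.2 |
| gamma | 2.50 | 1.8 | 38.7 |
| gamma | 3.00 | 1.7 | 37.7 |
| gamma | 4.00 | 1.8 | 35.3 |
| delta | 0.250 | 0 | 67.3 |
| delta | 0.667 | 0 | 48.7 |
| delta | 1.33 | 1.3 | 41.3 |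
| delta | 2.00 | 1.9 | 40.6 |
| delta | 3.00 | 3.9 | 37.2 |
| delta | 4.00 | 4.6 | 35.4 |

(standard deviation of a reading: 0.3 percentage points)

- solid substrate is a solid; its amount is given per volume of the solution
- at the start none of the solid substrate is in solution

* target at 6.0 h, in percent of the solid substrate charged
* the change that raises the amount of target at 6.0 h, in percent of the solid substrate charged most ("none" if none brings more than 2 percentage points) (south-east / west / north-west / south / none)
* amount of target at 6.0 h, in percent of the solid substrate charged, after north-west

- south-east: doubling the dissolution coefficient of the solid substrate, all else as stated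
- west: doubling the solubility of the solid substrate, all else as stated
- north-west: doubling the amount of second nucleophile, all else as stated
- south: doubling the amount of first nucleophile, all else as stated

We suppose that the solid dissolves to saturation and that dissolved material leaks slowly into a short-lived intermediate, for which the two nucleophiles compete. Each capture has a rate proportional to its nucleophile, so target receives this share of the turnover:

share = c(first nucleophile) / (c(first nucleophile) + σ·c(second nucleophile))

The last target readings of the two runs, 1.8% and 4.6%, give, with the scatter of such small readings:

σ = 16.9

This selectivity factor, how many times faster the second nucleophile captures than the first at equal concentration, is our carried quantity.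

Taking the turnover as steady and the same at any c(first nucleophile), the last target reading of the delta run, scaled to 6.0 h, gives a turnover of 14.1%; the creep of its solid, scaled to that time, gives 13.3%.

First round: share 32.2%, target 4.53%.

Second round: captures lower the mean c(second nucleophile) to 9.50 mM, so target is 4.85%.

Going round likewise, north-west gives 2.83%. South gains 2.4 percentage points. West, if the turnover follows what is dissolved and the 58.7% gone from the solid in the delta run at 1.33 h doubles, up to the whole charge, gains 3.4 points, more than south, so we choose west.

The forecast gives 4% (3% to 5.2%), chooses north-west and puts that change at 7.5% (4.5% to 10%), reasoning that “Doubling the second nucleophile doubles the intermediate”. Our reckoning differs from it on north-west and on the choice.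

The flask gives 5.29%; west is best at 3.4 points, and north-west moves target by −1.9 points, to 3.41%.

    solid substrate ⇌ starting material, rate k1*(cs1 - [starting material]) while solid is left; crystals form when [starting material] > cs1 (solubility = 12.0 mM, k = 3.40 h⁻¹)
    starting material → intermediate (k = 0.0370 h⁻¹)
    first nucleophile + intermediate → target (k = 280 M⁻¹ h⁻¹)
    second nucleophile + intermediate → other capture product (k = 2700 M⁻¹ h⁻¹)
    target ⇌ isomer of the product (K = 2.50, k = 0.0190 h⁻¹)

In this flask the intermediate's half-life by the second nucleophile, 1.5 min at the charged amounts, is shorter than the 1.8 min by the first at 0.268 h, and at 6.00 h other capture product stands at 6.33% against 5.29% of target. With 18 mM of second nucleophile, two rounds with σ give 3.21% of target, and that flask holds 3.79%.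

(All runs come from a simulation from invented constants, and the scatter is random.)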